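**Plan** (prenyl = 3-methylbut-2-en-1-yl, MOM = methoxymethyl)
1. Ring C contains an acyloin: the ketone carbon C4 (on ring A) is bonded to the carbinol carbon C3. The first cut is therefore C3–C4, which opens ring C to a dialdehyde whose two formyl carbons have the same polarity.
2. The next cuts are O1–C2 (salicylaldehyde-type phenol + mandelate) and C2–C1' (ring B arylmagnesium + ethyl glyoxylate). The three prenyl groups go back to aqueous phenolate C-alkylations.
3. Forward: the ring A and ring B fragments are prenylated and MOM-protected, joined at O1–C2 and adjusted to the dialdehyde. Ring C is closed last by carbene umpolung of the ring A formyl group.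
4. The enabling feature is C2–H. It is benzylic to ring B, bound to O1 and α to the C3 formyl group, so C2 is configurationally labile in the dialdehyde and all earlier material can be racemic.
5. Stereochemistry: a chiral triazolylidene sets C3 by catalyst control and selects C2 by dynamic kinetic resolution towards the 2,3-trans (2R,3R) product. Mild acid then removes both MOM groups.

Key step: step 9

Assumption: one antipode of the aminoindanol-derived triazolium salt is taken to deliver the (3R) carbinol, by analogy with aldehyde–ketone closures over the same tether; both antipodes are commercial.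

**Step 1**
Reactants: 1 2,4-dihydroxybenzaldehyde; 2 prenyl bromide
Product: 3 2,4-dihydroxy-3-prenylbenzaldehyde
Conditions: KOH (2 equiv), H2O, 0 °C to rt; chromatography
Reagents that add atoms: none
Why: Phenolate C-alkylation in water is a known direct C-prenylation of 2,4-dihydroxyaryl carbonyl compounds, because hydrogen-bond solvation of the oxygens diverts attack to carbon and C3, flanked by both oxygens, is the most nucleophilic ring position.

**Step 2**
Reactants: 3 2,4-dihydroxy-3-prenylbenzaldehyde
Product: 4 2-hydroxy-4-(methoxymethoxy)-3-prenylbenzaldehyde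
Conditions: MOMCl (1.1 equiv), K2CO3, acetone, rt
Reagents that add atoms: chloromethyl methyl ether (MOMCl), COCCl
Why: In this selective Williamson-type etherification the 2-OH is held in a hydrogen bond to the formyl oxygen, so the weak base ionises and alkylates only the 4-OH.

**Step 3**
Reactants: 5 4-iodophenol; 2 prenyl bromide
Product: 6 4-iodo-2,6-diprenylphenol
Conditions: KOH (aq), 2 (2.5 equiv), H2O, rt
Reagents that add atoms: none
Why: This is the same aqueous phenolate C-alkylation, known as the o,o'-diprenylation of p-halophenols, and the blocked para position leaves only the two ortho carbons open.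

**Step 4**
Reactants: 6 4-iodo-2,6-diprenylphenol
Product: 7 5-iodo-2-(methoxymethoxy)-1,3-diprenylbenzene
Conditions: NaH, MOMCl, THF–DMF, 0 °C to rt
Reagents that add atoms: chloromethyl methyl ether (MOMCl), COCCl
Why: Standard MOM ether formation works here because the fully formed sodium phenoxide and the very reactive chloromethyl ether overcome the two flanking prenyl groups.

**Step 5**
Reactants: 7 5-iodo-2-(methoxymethoxy)-1,3-diprenylbenzene; 8 ethyl glyoxylate
Product: 10 ethyl (±)-2-hydroxy-2-[4-(methoxymethoxy)-3,5-diprenylphenyl]acetate, via arylmagnesium chloride 9 (not isolated)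
Conditions: i-PrMgCl·LiCl, THF, 0 °C to rt; then 8 (freshly distilled, 2 equiv), −78 to −20 °C; aq NH4Cl
Reagents that add atoms: none
Why: Iodine–magnesium exchange and Grignard addition to the formyl group of the glyoxylate, which is far more electrophilic than its ester, give the mandelate as a racemate, and this is harmless because the centre becomes labile in 13.

**Step 6**
Reactants: 4 2-hydroxy-4-(methoxymethoxy)-3-prenylbenzaldehyde; 10 ethyl (±)-mandelate
Product: 11 ethyl (±)-2-[6-formyl-3-(methoxymethoxy)-2-prenylphenoxy]-2-[4-(methoxymethoxy)-3,5-diprenylphenyl]acetate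
Conditions: PPh3, DIAD, THF, 0 °C to rt
Reagents that add atoms: none
Why: In this Mitsunobu etherification the acidic salicylaldehyde-type phenol displaces the oxyphosphonium group of a carbonyl-flanked benzylic carbinol by SN2, a carbinol that has no β-hydrogen to eliminate.

**Step 7**
Reactants: 11 ether ester aldehyde
Product: 12 (±)-2-[6-(hydroxymethyl)-3-(methoxymethoxy)-2-prenylphenoxy]-2-[4-(methoxymethoxy)-3,5-diprenylphenyl]ethan-1-ol
Conditions: LiAlH4, THF, 0 °C
Reagents that add atoms: none
Why: Hydride reduction takes the ester and the aryl aldehyde to the same oxidation level in one operation and leaves the aryl ethers, acetals and alkenes untouched.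

**Step 8**
Reactants: 12 diol
Product: 13 (±)-4-(methoxymethoxy)-2-{1-[4-(methoxymethoxy)-3,5-diprenylphenyl]-2-oxoethoxy}-3-prenylbenzaldehyde
Conditions: Dess–Martin periodinane (2.5 equiv), CH2Cl2, 0 °C to rt; short filtration, used at once under Ar
Reagents that add atoms: none
Why: The double Dess–Martin oxidation is fast, anhydrous and near neutral, so both alcohols stop at the aldehyde while the trisubstituted alkenes and MOM ethers survive.

**Step 9**
Reactants: 13 dialdehyde
Product: 15 (2R,3R)-3-hydroxy-7-(methoxymethoxy)-2-[4-(methoxymethoxy)-3,5-diprenylphenyl]-8-prenylchroman-4-one, via Breslow enaminol 14 (not isolated)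
Conditions: cis-2-(pentafluorophenyl)-5a,10b-dihydro-4H,6H-indeno[2,1-b][1,2,4]triazolo[4,3-d][1,4]oxazin-2-ium tetrafluoroborate (10 mol %) of the handedness that delivers (2R,3R)-15, i-Pr2NEt (1 equiv), 4 Å MS, toluene, Ar, 0 °C to rt
Reagents that add atoms: none
Why: Proposed new method: the triazolylidene adds to the ring A formyl group (future C4), proton transfer gives Breslow enaminol 14, its nucleophilic carbon attacks the aliphatic formyl carbon (future C3) with proton relay from the enol OH, and collapse releases the carbene and the acyloin. The closest known reaction type is the enantioselective carbene-catalysed intramolecular crossed benzoin of 2-(2-oxoalkoxy)benzaldehydes (aldehyde donor, ketone acceptor) to 3-hydroxychroman-4-ones, including its dynamic kinetic variant on configurationally labile keto aldehydes; new here is a formyl acceptor whose own α-carbon is the labile stereocentre. Ring C closes in the favoured 6-(enolexo)-exo-trig mode. C3 is set by the catalyst, whose indane wall shields one face of the planar enaminol and, through the OH···O=C hydrogen bond, fixes which face of the acceptor formyl group is presented. C2 is set by Curtin–Hammett selection: the triply activated C2–H lets i-Pr2NEt interconvert (R)- and (S)-13 through the enol faster than closure, and only (R)-13 should reach the catalyst-preferred transition state with the ring B aryl group pseudo-equatorial and anti to the forming C3–O bond, which is also the thermodynamically preferred 2,3-trans arrangement. The step needs donor/acceptor chemoselectivity, which is secured because the ring A aldehyde gives a conjugated enaminol whereas the aliphatic formyl group sits on a tertiary carbon whose carbene adduct meets allylic 1,3-strain on deprotonation, and because the C8 prenyl group gears the ether side chain towards the ring A formyl group; the weak base and low temperature hold back aryloxide expulsion, aldol closure through C2 and epimerisation of 15.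

**Step 10**
Reactants: 15 bis-MOM dihydroflavonol
Product: 16 (2R,3R)-3,7-dihydroxy-2-(4-hydroxy-3,5-diprenylphenyl)-8-prenylchroman-4-one (CNP0316331.1)
Conditions: 3 M aq HCl, MeOH, 45 °C, short reaction time
Reagents that add atoms: none
Why: Acid-catalysed transacetalisation of aryl MOM ethers to methanol is routine for prenylated flavonoids, is milder than what o-prenylphenol-to-chroman cyclisation needs, and avoids base, so neither C3 enolisation nor quinone-methide opening at C2 can scramble the stereocentres.

**Compound list**
1 | 2,4-dihydroxybenzaldehyde | O=Cc1ccc(O)cc1O | starting material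
2 | prenyl bromide (1-bromo-3-methylbut-2-ene) | CC(C)=CCBr | starting material
3 | 2,4-dihydroxy-3-prenylbenzaldehyde | O=Cc1ccc(O)c(CC=C(C)C)c1O | intermediate
4 | 2-hydroxy-4-(methoxymethoxy)-3-prenylbenzaldehyde | O=Cc1ccc(OCOC)c(CC=C(C)C)c1O | intermediate
5 | 4-iodophenol | Oc1ccc(I)cc1 | starting material
6 | 4-iodo-2,6-diprenylphenol | Oc1c(CC=C(C)C)cc(I)cc1CC=C(C)C | intermediate
7 | 5-iodo-2-(methoxymethoxy)-1,3-diprenylbenzene | COCOc1c(CC=C(C)C)cc(I)cc1CC=C(C)C | intermediate
8 | ethyl glyoxylate (ethyl 2-oxoacetate) | CCOC(=O)C=O | starting material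
9 | [4-(methoxymethoxy)-3,5-diprenylphenyl]magnesium chloride | COCOc1c(CC=C(C)C)cc([Mg]Cl)cc1CC=C(C)C | intermediate
10 | ethyl (±)-2-hydroxy-2-[4-(methoxymethoxy)-3,5-diprenylphenyl]acetate | CCOC(=O)C(O)c1cc(CC=C(C)C)c(OCOC)c(CC=C(C)C)c1 | intermediate
11 | ethyl (±)-2-[6-formyl-3-(methoxymethoxy)-2-prenylphenoxy]-2-[4-(methoxymethoxy)-3,5-diprenylphenyl]acetate | CCOC(=O)C(Oc1c(C=O)ccc(OCOC)c1CC=C(C)C)c1cc(CC=C(C)C)c(OCOC)c(CC=C(C)C)c1 | intermediate
12 | (±)-2-[6-(hydroxymethyl)-3-(methoxymethoxy)-2-prenylphenoxy]-2-[4-(methoxymethoxy)-3,5-diprenylphenyl]ethan-1-ol | OCC(Oc1c(CO)ccc(OCOC)c1CC=C(C)C)c1cc(CC=C(C)C)c(OCOC)c(CC=C(C)C)c1 | intermediate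
13 | (±)-4-(methoxymethoxy)-2-{1-[4-(methoxymethoxy)-3,5-diprenylphenyl]-2-oxoethoxy}-3-prenylbenzaldehyde | O=CC(Oc1c(C=O)ccc(OCOC)c1CC=C(C)C)c1cc(CC=C(C)C)c(OCOC)c(CC=C(C)C)c1 | intermediate
14 | Breslow enaminol from (R)-13 and the cis-fused triazolylidene (enaminol C=C geometry not defined; catalyst stereochemistry not shown) | OC(=C1N(c2c(F)c(F)c(F)c(F)c2F)N=C2COC3Cc4ccccc4C3N12)c1ccc(OCOC)c(CC=C(C)C)c1O[C@@H](C=O)c1cc(CC=C(C)C)c(OCOC)c(CC=C(C)C)c1 | intermediate
15 | (2R,3R)-3-hydroxy-7-(methoxymethoxy)-2-[4-(methoxymethoxy)-3,5-diprenylphenyl]-8-prenylchroman-4-one | CC(C)=CCc1cc([C@H]2Oc3c(ccc(OCOC)c3CC=C(C)C)C(=O)[C@@H]2O)cc(CC=C(C)C)c1OCOC | intermediate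
16 | (2R,3R)-3,7-dihydroxy-2-(4-hydroxy-3,5-diprenylphenyl)-8-prenylchroman-4-one | CC(C)=CCc1cc([C@H]2Oc3c(ccc(O)c3CC=C(C)C)C(=O)[C@@H]2O)cc(CC=C(C)C)c1O | target

**Step count**
Total steps: 10. Longest linear sequence: 8 (steps 3–10, from 5).

**Steps most likely to fail**

**1. Step 9.**
- What may go wrong:
  - The donor and acceptor roles may reverse.
  - Carbene attack at the aliphatic formyl group may expel the ring A phenoxide.
  - The base may trigger aldol closure through C2.
  - Racemisation of 13 may be too slow relative to closure, so that stereoselection collapses.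
- Fallback (from 4 and 7, back at 16): the C3–C4 closure is given up in favour of the known chalcone epoxide route.
  - Phenol 4 is capped (NaH, MOMCl) to 2,4-bis(methoxymethoxy)-3-prenylbenzaldehyde F1.
  - MeMgBr gives 1-[2,4-bis(methoxymethoxy)-3-prenylphenyl]ethan-1-ol F2.
  - Dess–Martin oxidation gives 1-[2,4-bis(methoxymethoxy)-3-prenylphenyl]ethan-1-one F3.
  - Iodide 7 is formylated (i-PrMgCl·LiCl, then DMF) to 4-(methoxymethoxy)-3,5-diprenylbenzaldehyde F4.
  - Claisen–Schmidt condensation of the ketone and the aldehyde (KOH, EtOH) gives the (E)-chalcone F5.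
  - Juliá–Colonna epoxidation (poly-L-leucine, urea–H2O2, DBU, THF) attacks only the enone and should give the (2R,3S)-epoxy ketone F6.
  - HCl in MeOH removes the three MOM groups. The freed 2'-OH opens the epoxide at the benzylic carbon with inversion while the α-carbon keeps its configuration, giving 16 directly.

**2. Step 8.**
- What may go wrong:
  - The new α-aryl-α-aryloxy aldehyde may enolise during oxidation and work-up, followed by autoxidation or aldol closure.
  - A lactol may form after the first oxidation and be over-oxidised.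
- Fallback (from 11, back at 13): the aliphatic aldehyde is reached by reduction instead of oxidation, and the aromatic aldehyde is unmasked last.
  - HC(OMe)3 with catalytic PPTS in MeOH converts 11 into the ring A dimethyl acetal ester F7.
  - i-Bu2AlH in toluene at −78 °C stops at the chelated hemiacetal aluminate of the α-aryloxy ester and gives the α-aryloxy aldehyde acetal F8.
  - Wet silica gel with a trace of oxalic acid in CH2Cl2 hydrolyses the electron-rich aryl acetal far faster than the MOM ethers and gives 13.

**3. Step 6.**
- What may go wrong: the SN2 displacement may be sluggish because the nucleophilic oxygen is flanked by the formyl and prenyl groups, so that alkylation of the reduced azodicarboxylate takes over.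
- Fallback (from 10, back at 11): the electrophile is preformed and a free phenoxide is used.
  - Appel bromination (CBr4, PPh3, CH2Cl2, 0 °C) gives ethyl 2-bromo-2-[4-(methoxymethoxy)-3,5-diprenylphenyl]acetate F9.
  - Williamson etherification with 4 (Cs2CO3, DMF, rt) then gives 11. This is the established way to make 2-(2-formylphenoxy)-2-arylacetates.

**Further compounds**
F1 | step 9 | 2,4-bis(methoxymethoxy)-3-prenylbenzaldehyde | O=Cc1ccc(OCOC)c(CC=C(C)C)c1OCOC
F2 | step 9 | (±)-1-[2,4-bis(methoxymethoxy)-3-prenylphenyl]ethan-1-ol | CC(O)c1ccc(OCOC)c(CC=C(C)C)c1OCOC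
F3 | step 9 | 1-[2,4-bis(methoxymethoxy)-3-prenylphenyl]ethan-1-one | CC(=O)c1ccc(OCOC)c(CC=C(C)C)c1OCOC
F4 | step 9 | 4-(methoxymethoxy)-3,5-diprenylbenzaldehyde | O=Cc1cc(CC=C(C)C)c(OCOC)c(CC=C(C)C)c1
F5 | step 9 | (E)-1-[2,4-bis(methoxymethoxy)-3-prenylphenyl]-3-[4-(methoxymethoxy)-3,5-diprenylphenyl]prop-2-en-1-one | O=C(/C=C/c1cc(CC=C(C)C)c(OCOC)c(CC=C(C)C)c1)c1ccc(OCOC)c(CC=C(C)C)c1OCOC
F6 | step 9 | [2,4-bis(methoxymethoxy)-3-prenylphenyl]{(2R,3S)-3-[4-(methoxymethoxy)-3,5-diprenylphenyl]oxiran-2-yl}methanone | O=C(c1ccc(OCOC)c(CC=C(C)C)c1OCOC)[C@@H]1O[C@H]1c1cc(CC=C(C)C)c(OCOC)c(CC=C(C)C)c1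
F7 | step 8 | ethyl (±)-2-[6-(dimethoxymethyl)-3-(methoxymethoxy)-2-prenylphenoxy]-2-[4-(methoxymethoxy)-3,5-diprenylphenyl]acetate | CCOC(=O)C(Oc1c(C(OC)OC)ccc(OCOC)c1CC=C(C)C)c1cc(CC=C(C)C)c(OCOC)c(CC=C(C)C)c1
F8 | step 8 | (±)-2-[6-(dimethoxymethyl)-3-(methoxymethoxy)-2-prenylphenoxy]-2-[4-(methoxymethoxy)-3,5-diprenylphenyl]acetaldehyde | O=CC(Oc1c(C(OC)OC)ccc(OCOC)c1CC=C(C)C)c1cc(CC=C(C)C)c(OCOC)c(CC=C(C)C)c1
F9 | step 6 | ethyl (±)-2-bromo-2-[4-(methoxymethoxy)-3,5-diprenylphenyl]acetate | CCOC(=O)C(Br)c1cc(CC=C(C)C)c(OCOC)c(CC=C(C)C)c1
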